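**Retrosynthetic overview**

1. 8-Hydroxyluteolin 7-sulfate ⇐ ammonolysis of its 5,8,3',4'-tetraacetate ⇐ sulfation of the 7-OH tetraacetate ⇐ 7-selective deacetylation of hypolaetin pentaacetate ⇐ BBr3 demethylation of 5,7,8,3',4'-pentamethoxyflavone ⇐ hydrodebromination of its 3-bromo derivative.
2. Feature used: in ring C, C3 is the only carbon that bears neither oxygen nor aryl, a bare CH between C2 (bonded to O1 and ring B) and the C4 carbonyl. Ring C is therefore the furan ring of a 2-aryl-3-silyloxybenzofuran plus one inserted carbon, and the 3-bromoflavone is cut at C2–C3 and C3–C4 into that benzofuran and dibromocarbene from bromoform.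
3. Silyloxybenzofuran ⇐ 2-aryl-4,6,7-trimethoxybenzofuran-3(2H)-one ⇐ intramolecular Friedel–Crafts acylation (C3–C3a) of an α-aryloxy arylacetic acid ⇐ rhodium-carbenoid O–H insertion (O1–C2) between 2,3,5-trimethoxyphenol and the diazo ester of methyl (3,4-dimethoxyphenyl)acetate.
4. 2,3,5-Trimethoxyphenol ⇐ o-vanillin by Elbs oxidation, O-methylation and Baeyer–Villiger oxidation.
5. Ring order: rings A and B are bought; the furan ring is closed in step 7 and enlarged to the pyranone ring C in step 9.

Key step: step 9

Assumption: the target is drawn as the free hydrogen sulfate, so the last step ends with protonation of the ammonium salt by one equivalent of cold dilute HCl; in practice the compound would be stored as a salt, because free aryl hydrogen sulfates hydrolyse on standing. Compounds 9–12 and 15 are racemates, which is immaterial because the target has no stereocentre.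

**Route**

Step 1
Reactants: 1 2-hydroxy-3-methoxybenzaldehyde (o-vanillin)
Product: 3 2,5-dihydroxy-3-methoxybenzaldehyde, via aryl potassium sulfate 2 (not isolated)
Conditions: K2S2O8, NaOH (aq), 0 °C to rt; then HCl (aq), 80 °C
Reagents that add atoms: potassium peroxodisulfate, [K+].[K+].[O-]S(=O)(=O)OOS(=O)(=O)[O-]
Why: Elbs persulfate oxidation, in which the phenoxide of 1 should attack a peroxide oxygen through C5, the free position para to the phenoxide oxygen, and acid hydrolysis of the aryl sulfate 2 then frees the 5-hydroxyl.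

Step 2
Reactants: 3 2,5-dihydroxy-3-methoxybenzaldehyde
Product: 4 2,3,5-trimethoxybenzaldehyde
Conditions: MeI, K2CO3, DMF (degassed), rt to 40 °C
Reagents that add atoms: iodomethane, CI
Why: Williamson O-methylation (SN2 on iodomethane) of both phenols, the aldehyde having no enolisable hydrogen and staying inert.

Step 3
Reactants: 4 2,3,5-trimethoxybenzaldehyde
Product: 6 2,3,5-trimethoxyphenol, via 2,3,5-trimethoxyphenyl formate 5 (not isolated)
Conditions: mCPBA, CH2Cl2, 0 °C to rt; then K2CO3 (cat.), MeOH, rt
Reagents that add atoms: 3-chloroperoxybenzoic acid (mCPBA), OOC(=O)c1cccc(Cl)c1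
Why: Baeyer–Villiger (Dakin-type) oxidation, in which the electron-rich trimethoxyphenyl group migrates in preference to hydrogen in the Criegee adduct and the labile formate 5 is cleaved by base-catalysed methanolysis.

Step 4
Reactants: 7 methyl (3,4-dimethoxyphenyl)acetate
Product: 8 methyl 2-diazo-2-(3,4-dimethoxyphenyl)acetate
Conditions: 4-acetamidobenzenesulfonyl azide, DBU, MeCN, 0 °C to rt
Reagents that add atoms: 4-acetamidobenzenesulfonyl azide, CC(=O)Nc1ccc(cc1)S(=O)(=O)N=[N+]=[N-]
Why: Regitz diazo transfer, the benzylic ester enolate formed by DBU attacking the terminal azide nitrogen and expelling the sulfonamide.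

Step 5
Reactants: 6 2,3,5-trimethoxyphenol; 8 methyl 2-diazo-2-(3,4-dimethoxyphenyl)acetate
Product: 9 methyl 2-(3,4-dimethoxyphenyl)-2-(2,3,5-trimethoxyphenoxy)acetate (racemic)
Conditions: Rh2(OAc)4 (1 mol %), CH2Cl2, rt, slow addition of 8
Reagents that add atoms: none
Why: Rhodium-carbenoid O–H insertion, in which the phenol oxygen attacks the donor/acceptor carbenoid and a proton shift in the oxonium ylide gives the aryl ether; the new stereocentre forms without control, which does not matter because it becomes sp2 in step 8.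

Step 6
Reactants: 9 methyl 2-(3,4-dimethoxyphenyl)-2-(2,3,5-trimethoxyphenoxy)acetate
Product: 10 2-(3,4-dimethoxyphenyl)-2-(2,3,5-trimethoxyphenoxy)acetic acid (racemic)
Conditions: LiOH, THF/MeOH/H2O, rt; then 1 M HCl
Reagents that add atoms: lithium hydroxide, [Li+].[OH-]
Why: Ester saponification (acyl–oxygen cleavage by hydroxide), which leaves the aryl and benzylic ethers untouched.

Step 7
Reactants: 10 2-(3,4-dimethoxyphenyl)-2-(2,3,5-trimethoxyphenoxy)acetic acid
Product: 12 2-(3,4-dimethoxyphenyl)-4,6,7-trimethoxy-1-benzofuran-3(2H)-one (racemic), via mixed trifluoroacetic anhydride 11 (not isolated)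
Conditions: (CF3CO)2O, CH2Cl2, 0 °C to rt, under Ar; aq NaHCO3 work-up
Reagents that add atoms: none
Why: Intramolecular Friedel–Crafts acylation through the mixed anhydride, where the tether lets only C6 of the phenoxy ring attack (ortho to the ether oxygen, ortho to one methoxy group and para to another) and five-membered ring closure gives the benzofuranone.

Step 8
Reactants: 12 2-(3,4-dimethoxyphenyl)-4,6,7-trimethoxy-1-benzofuran-3(2H)-one
Product: 13 tert-butyl{[2-(3,4-dimethoxyphenyl)-4,6,7-trimethoxy-1-benzofuran-3-yl]oxy}dimethylsilane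
Conditions: TBSOTf, Et3N, CH2Cl2, 0 °C, under Ar
Reagents that add atoms: tert-butyldimethylsilyl trifluoromethanesulfonate, CC(C)(C)[Si](C)(C)OS(=O)(=O)C(F)(F)F
Why: Silyl enol ether formation, with silylation directed to oxygen because it aromatises the furan ring; the C2 stereocentre disappears.

Step 9
Reactants: 13 tert-butyl{[2-(3,4-dimethoxyphenyl)-4,6,7-trimethoxy-1-benzofuran-3-yl]oxy}dimethylsilane; 14 bromoform
Product: 17 3-bromo-2-(3,4-dimethoxyphenyl)-5,7,8-trimethoxy-4H-chromen-4-one, via dibromocyclopropane adduct 15 (not isolated), via 3-bromo-4-silyloxyflavylium bromide 16 (not isolated)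
Conditions: CHBr3 (3 equiv), KOC(CH3)3 (4 equiv), PhMe–hexane, −20 °C to rt; then 1 M HCl, THF, rt
Reagents that add atoms: none
Why: Proposed new method: KOC(CH3)3 deprotonates bromoform and loss of bromide gives dibromocarbene, which as an electrophile should add across C2–C3 of 13 to give the cis-fused gem-dibromocyclopropane 15; the bromide endo to the five-membered ring then leaves while the old C2–C3 σ bond opens in a disrotatory two-electron electrocyclic process, so that the carbene carbon becomes C3, bonded to C2 and C4, in the aromatic 4-silyloxyflavylium ion 16, and transfer of the silyl group to bromide leaves the C4 carbonyl of 17. The closest known reaction types are the dihalocarbene ring expansion of cyclic silyl enol ethers to 2-halocycloalk-2-enones and the Ciamician–Dennstedt enlargement of indoles and benzofurans by dihalocarbenes. Ring C is closed by ring enlargement (a [2+1] cycloaddition followed by cyclopropyl-to-allyl cation opening) and not by cyclisation of a chain, the furan ring growing from five to six members. No stereocentre remains, since both cyclopropane stereocentres of racemic 15 become sp2. The step needs chemoselectivity for the C2–C3 bond over the two methoxylated benzene rings, which the substrate secures because this bond carries two oxygen donors (OSi at C3, O1 at C2) and is the least aromatic π bond, and it needs the silyl ether to outlast the alkoxide, for which the bulky TBS group, a non-polar solvent and low temperature are chosen. Should tert-butoxide add to C2 of 16 instead, the acidic work-up would return the same flavylium ion and hence 17.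

Step 10
Reactants: 17 3-bromo-2-(3,4-dimethoxyphenyl)-5,7,8-trimethoxy-4H-chromen-4-one
Product: 18 2-(3,4-dimethoxyphenyl)-5,7,8-trimethoxy-4H-chromen-4-one
Conditions: Pd(PPh3)4 (5 mol %, zerovalent palladium), HCO2H, Et3N, DMF, 80 °C
Reagents that add atoms: none
Why: Palladium-catalysed hydrodehalogenation, by oxidative addition of zerovalent palladium into the C3–Br bond, exchange of bromide for formate, loss of CO2 and reductive elimination of C3–H, which leaves the C2–C3 double bond and the methyl ethers untouched.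

Step 11
Reactants: 18 2-(3,4-dimethoxyphenyl)-5,7,8-trimethoxy-4H-chromen-4-one
Product: 19 2-(3,4-dihydroxyphenyl)-5,7,8-trihydroxy-4H-chromen-4-one (hypolaetin)
Conditions: BBr3 (excess), CH2Cl2, −78 °C to rt, under Ar; then H2O, 0 °C
Reagents that add atoms: none
Why: Lewis-acid ether cleavage, in which BBr3 coordinates each methoxy oxygen and bromide removes the methyl group by SN2 with the aryl–oxygen bonds intact; the low temperature and the absence of hot protic acid should avoid Wessely–Moser isomerisation of the 5,7,8-trioxygenated ring A.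

Step 12
Reactants: 19 hypolaetin
Product: 20 2-(3,4-diacetoxyphenyl)-4-oxo-4H-chromene-5,7,8-triyl triacetate (hypolaetin pentaacetate)
Conditions: Ac2O, pyridine, DMAP (cat.), rt, under Ar
Reagents that add atoms: acetic anhydride, CC(=O)OC(C)=O
Why: DMAP-catalysed O-acylation of all five phenols, including the hydrogen-bonded 5-OH, which also protects the oxidation-prone ring A.

Step 13
Reactants: 20 hypolaetin pentaacetate
Product: 21 2-(3,4-diacetoxyphenyl)-7-hydroxy-4-oxo-4H-chromene-5,8-diyl diacetate
Conditions: PhSH (1.1 equiv), imidazole (cat.), NMP, 0 °C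
Reagents that add atoms: none
Why: Regioselective thiolysis (acyl transfer to thiophenolate), the 7-acetate being the most electrophilic because the 7-phenoxide, para-conjugated with the C4 carbonyl, is the best leaving group.

Step 14
Reactants: 21 2-(3,4-diacetoxyphenyl)-7-hydroxy-4-oxo-4H-chromene-5,8-diyl diacetate
Product: 22 pyridinium 2-(3,4-diacetoxyphenyl)-5,8-diacetoxy-4-oxo-4H-chromen-7-yl sulfate
Conditions: SO3·pyridine (3 equiv), DMF, rt
Reagents that add atoms: sulfur trioxide–pyridine complex, [O-]S(=O)(=O)[n+]1ccccc1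
Why: O-sulfation of a phenol by sulfur trioxide transfer from the pyridine complex, the 7-OH being the only free hydroxyl and no strong base being added, to hold back acetyl migration from O8.

Step 15
Reactants: 22 pyridinium 2-(3,4-diacetoxyphenyl)-5,8-diacetoxy-4-oxo-4H-chromen-7-yl sulfate
Product: 24 2-(3,4-dihydroxyphenyl)-5,8-dihydroxy-4-oxo-4H-chromen-7-yl hydrogen sulfate (8-hydroxyluteolin 7-sulfate), via ammonium salt 23 (not isolated)
Conditions: NH3 (7 M in MeOH), 0 °C to rt, under Ar; then HCl (aq, 1.0 equiv), 0 °C, C18 reversed-phase desalting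
Reagents that add atoms: none
Why: Ammonolysis of the four aryl acetates (acyl transfer to ammonia), under which the aryl sulfate monoester is stable, followed by protonation of the sulfate with one equivalent of cold mineral acid.

**Compound list**

1 | 2-hydroxy-3-methoxybenzaldehyde (o-vanillin) | COc1cccc(C=O)c1O | starting material
2 | potassium 3-formyl-4-hydroxy-5-methoxyphenyl sulfate | COc1cc(OS(=O)(=O)[O-])cc(C=O)c1O.[K+] | intermediate
3 | 2,5-dihydroxy-3-methoxybenzaldehyde | COc1cc(O)cc(C=O)c1O | intermediate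
4 | 2,3,5-trimethoxybenzaldehyde | COc1cc(OC)c(OC)c(C=O)c1 | intermediate
5 | 2,3,5-trimethoxyphenyl formate | COc1cc(OC)c(OC)c(OC=O)c1 | intermediate
6 | 2,3,5-trimethoxyphenol | COc1cc(O)c(OC)c(OC)c1 | intermediate
7 | methyl (3,4-dimethoxyphenyl)acetate | COC(=O)Cc1ccc(OC)c(OC)c1 | starting material
8 | methyl 2-diazo-2-(3,4-dimethoxyphenyl)acetate | COC(=O)C(=[N+]=[N-])c1ccc(OC)c(OC)c1 | intermediate
9 | methyl 2-(3,4-dimethoxyphenyl)-2-(2,3,5-trimethoxyphenoxy)acetate (racemic) | COC(=O)C(Oc1cc(OC)cc(OC)c1OC)c1ccc(OC)c(OC)c1 | intermediate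
10 | 2-(3,4-dimethoxyphenyl)-2-(2,3,5-trimethoxyphenoxy)acetic acid (racemic) | OC(=O)C(Oc1cc(OC)cc(OC)c1OC)c1ccc(OC)c(OC)c1 | intermediate
11 | 2-(3,4-dimethoxyphenyl)-2-(2,3,5-trimethoxyphenoxy)acetic trifluoroacetic anhydride (racemic) | O=C(OC(=O)C(F)(F)F)C(Oc1cc(OC)cc(OC)c1OC)c1ccc(OC)c(OC)c1 | intermediate
12 | 2-(3,4-dimethoxyphenyl)-4,6,7-trimethoxy-1-benzofuran-3(2H)-one (racemic) | COc1cc(OC)c2c(c1OC)OC(c1ccc(OC)c(OC)c1)C2=O | intermediate
13 | tert-butyl{[2-(3,4-dimethoxyphenyl)-4,6,7-trimethoxy-1-benzofuran-3-yl]oxy}dimethylsilane | COc1cc(OC)c2c(O[Si](C)(C)C(C)(C)C)c(-c3ccc(OC)c(OC)c3)oc2c1OC | intermediate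
14 | bromoform | BrC(Br)Br | starting material
15 | gem-dibromocyclopropane adduct across C2–C3 of 13 (1,1-dibromo-1a-aryl-6b-silyloxy-1a,6b-dihydro-1H-cyclopropa[b][1]benzofuran; racemic, cis-fused) | COc1cc(OC)c2c(c1OC)OC1(c3ccc(OC)c(OC)c3)C(Br)(Br)C21O[Si](C)(C)C(C)(C)C | intermediate
16 | 3-bromo-4-[(tert-butyldimethylsilyl)oxy]-2-(3,4-dimethoxyphenyl)-5,7,8-trimethoxychromenylium bromide | COc1cc(OC)c2c(O[Si](C)(C)C(C)(C)C)c(Br)c(-c3ccc(OC)c(OC)c3)[o+]c2c1OC.[Br-] | intermediate
17 | 3-bromo-2-(3,4-dimethoxyphenyl)-5,7,8-trimethoxy-4H-chromen-4-one | COc1cc(OC)c2c(=O)c(Br)c(-c3ccc(OC)c(OC)c3)oc2c1OC | intermediate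
18 | 2-(3,4-dimethoxyphenyl)-5,7,8-trimethoxy-4H-chromen-4-one | COc1cc(OC)c2c(=O)cc(-c3ccc(OC)c(OC)c3)oc2c1OC | intermediate
19 | 2-(3,4-dihydroxyphenyl)-5,7,8-trihydroxy-4H-chromen-4-one (hypolaetin) | O=c1cc(-c2ccc(O)c(O)c2)oc2c(O)c(O)cc(O)c12 | intermediate
20 | 2-(3,4-diacetoxyphenyl)-4-oxo-4H-chromene-5,7,8-triyl triacetate | CC(=O)Oc1ccc(-c2cc(=O)c3c(OC(C)=O)cc(OC(C)=O)c(OC(C)=O)c3o2)cc1OC(C)=O | intermediate
21 | 2-(3,4-diacetoxyphenyl)-7-hydroxy-4-oxo-4H-chromene-5,8-diyl diacetate | CC(=O)Oc1ccc(-c2cc(=O)c3c(OC(C)=O)cc(O)c(OC(C)=O)c3o2)cc1OC(C)=O | intermediate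
22 | pyridinium 2-(3,4-diacetoxyphenyl)-5,8-diacetoxy-4-oxo-4H-chromen-7-yl sulfate | CC(=O)Oc1ccc(-c2cc(=O)c3c(OC(C)=O)cc(OS(=O)(=O)[O-])c(OC(C)=O)c3o2)cc1OC(C)=O.c1cc[nH+]cc1 | intermediate
23 | ammonium 2-(3,4-dihydroxyphenyl)-5,8-dihydroxy-4-oxo-4H-chromen-7-yl sulfate | O=c1cc(-c2ccc(O)c(O)c2)oc2c(O)c(OS(=O)(=O)[O-])cc(O)c12.[NH4+] | intermediate
24 | 8-hydroxyluteolin 7-sulfate | O=c1cc(-c2ccc(O)c(O)c2)oc2c(O)c(OS(=O)(=O)O)cc(O)c12 | target

**Step count**

Total: 15 steps. Longest linear sequence: 14 steps (steps 1–3, then 5–15); step 4 is a one-step side branch.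

**Steps most likely to fail**

Step 9 (proposed new method). The cycloaddition may be too slow at the tetrasubstituted, partly aromatic C2–C3 bond, so that the carbene is consumed by tert-butoxide, or the alkoxide may strip the silyl group before the carbene arrives. The fallback is the known chalcone route to flavones and sets out from phenol 6. Fries-type acetylation ortho to the hydroxyl with acetic acid and BF3·OEt2 at 90 °C should give 1-(2-hydroxy-3,4,6-trimethoxyphenyl)ethan-1-one F1. Claisen–Schmidt condensation of F1 with 3,4-dimethoxybenzaldehyde (KOH, EtOH, rt) should give (E)-3-(3,4-dimethoxyphenyl)-1-(2-hydroxy-3,4,6-trimethoxyphenyl)prop-2-en-1-one F2. Oxidative cyclisation of F2 with catalytic I2 in DMSO at 130 °C should give flavone 18, where the route is rejoined and steps 11–15 follow unchanged.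

Step 7. The activated acyl group may lose carbon monoxide to a stabilised aryloxy(aryl)methyl cation instead of acylating ring A, and the enolisable product may autoxidise at C2. The fallback reverses the order of bond formation (C3–C3a first, O1–C2 last) and sets out from phenol 6. Ortho C-acylation with (3,4-dimethoxyphenyl)acetic acid and BF3·OEt2 at 80 °C should give 2-(3,4-dimethoxyphenyl)-1-(2-hydroxy-3,4,6-trimethoxyphenyl)ethan-1-one F3. Enol-selective α-bromination with CuBr2 in EtOAc/CHCl3 at reflux should give 2-bromo-2-(3,4-dimethoxyphenyl)-1-(2-hydroxy-3,4,6-trimethoxyphenyl)ethan-1-one F4. NaOAc in EtOH should then close the furanone ring by intramolecular O-alkylation, which rejoins the route at 12.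

Step 13. Acetyl migration from O8 to the freed O7, or competing thiolysis of the 4'-acetate, would erode the regiocontrol on which the sulfation depends. The fallback drops the acetate detour and sets out from hypolaetin 19. Direct sulfation with Bu4NHSO4 and dicyclohexylcarbodiimide in pyridine at 4 °C, with the reagent limiting, should take the most acidic hydroxyl (7-OH) and give tetrabutylammonium 8-hydroxyluteolin 7-sulfate F5, to be separated from regioisomeric sulfates on Sephadex LH-20. Protonation of F5 with one equivalent of cold HCl and C18 desalting then gives the target 24 directly.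

**Further compounds**

F1 | step 9 | 1-(2-hydroxy-3,4,6-trimethoxyphenyl)ethan-1-one | CC(=O)c1c(O)c(OC)c(OC)cc1OC
F2 | step 9 | (E)-3-(3,4-dimethoxyphenyl)-1-(2-hydroxy-3,4,6-trimethoxyphenyl)prop-2-en-1-one | COc1ccc(/C=C/C(=O)c2c(O)c(OC)c(OC)cc2OC)cc1OC
F3 | step 7 | 2-(3,4-dimethoxyphenyl)-1-(2-hydroxy-3,4,6-trimethoxyphenyl)ethan-1-one | COc1ccc(CC(=O)c2c(O)c(OC)c(OC)cc2OC)cc1OC
F4 | step 7 | 2-bromo-2-(3,4-dimethoxyphenyl)-1-(2-hydroxy-3,4,6-trimethoxyphenyl)ethan-1-one (racemic) | COc1ccc(C(Br)C(=O)c2c(O)c(OC)c(OC)cc2OC)cc1OC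
F5 | step 13 | tetrabutylammonium 2-(3,4-dihydroxyphenyl)-5,8-dihydroxy-4-oxo-4H-chromen-7-yl sulfate | O=c1cc(-c2ccc(O)c(O)c2)oc2c(O)c(OS(=O)(=O)[O-])cc(O)c12.CCCC[N+](CCCC)(CCCC)CCCC
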